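(The runs come from a simulation for substances that don't exist, noise included.)

Of the 0.012 M of starting material charged to each flask, which is the limiting reagent for target since it stands below the 0.0180 M of reagent, the ledger has two entries, target and starting material left, and in violet at 10.0 min they read 48.3% and 51.8%, together 100%, so the books close within the scatter.

| setting | violet | teal | amber | eta | beta | epsilon |
|---|---|---|---|---|---|---|
| starting material | 0.012 M | 0.012 M | 0.012 M | 0.012 M | 0.012 M | 0.012 M |
| second substrate | 0.012 M | 0.0080 M | 0.018 M | 0.0120 M | 0.0120 M (fed, over 6.0 min) | 0.0120 M |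
| reagent | 0.018 M | 0.018 M | 0.018 M | 0.0180 M (fed, over 6.0 min) | 0.0180 M | 0.0180 M |
| free catalyst | 12 µM | 12 µM | 12 µM | 12 µM | 12 µM | 12 µM |
| remark | run made earlier | run made earlier | run made earlier | all else is in the flask from the start; the feed brings no volume worth counting | all else is in the flask from the start; the feed brings no volume worth counting | everything together at the start |
| time |  |  |  | 15 min | 15 min | 15 min |

| run | time / min | target / % | starting material / % |
|---|---|---|---|
| violet | 0.667 | 10.1 | 88.2 |
| violet | 1.33 | 18.4 | 83.1 |
| violet | 2.00 | 24.9 | 76.4 |
| violet | 3.00 | 29.2 | 71.6 |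
| violet | 5.00 | 39.0 | 60.1 |
| violet | 10.0 | 48.3 | 51.8 |
| teal | 1.33 | 20.7 | 81.8 |
| teal | 4.00 | 43.2 | 56.5 |
| teal | 6.00 | 54.3 | 49.4 |
| teal | 10.0 | 64.6 | 34.2 |
| teal | 15.0 | 71.8 | 28.1 |
| teal | 20.0 | 75.5 | 23.7 |
| amber | 3.00 | 20.8 | 78.6 |
| amber | 6.00 | 25.9 | 73.9 |
| amber | 10.0 | 27.3 | 73.1 |
| amber | 12.0 | 27.4 | 73.9 |
| amber | 15.0 | 25.4 | 71.4 |
| amber | 20.0 | 28.4 | 73.6 |

(scatter of a reading: 1 percentage point)

- on the list of suspects stand: reagent + catalyst intermediate B -> free catalyst + second product; second substrate + free catalyst <-> catalyst intermediate B; second substrate + catalyst intermediate B -> spent catalyst; reagent + catalyst intermediate A -> free catalyst + target; starting material + free catalyst <-> catalyst intermediate A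

- the flask that comes out highest in amount of target, in percent of the starting material charged, or "all alike" when all lie within 1.5 percentage points (eta / beta / epsilon / all alike)
- target at the end, in percent of the starting material charged, eta
- target at the end, in percent of the starting material charged, beta
- target at the end, in percent of the starting material charged, epsilon

The runs differ in where the left entry stops: amber stands near 73.6%, while teal, still creeping at 20.0 min, has 23.7%. On the list of suspects, second substrate turns catalyst intermediate B into spent catalyst, so we take each run's last reading as a measure of what its catalyst bought and weigh it thus: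

budget = ln(charge ÷ left) × (second substrate charged ÷ violet's charge), squared

violet: 0.658

teal: 0.640

amber: 0.690

mean: 0.662

This mean, the logarithmic conversion that a charge of catalyst buys at violet's second substrate, is the catalyst budget, and it has been read at one reagent level, 0.018 M. For epsilon, a repeat of violet, we reckon from it 48.4% target. We rank beta first, since its feed holds second substrate below the charge while the catalyst works, and we put no figure on eta, whose reagent lies outside what the budget was read at.

The forecast also ranks beta first, with eta 40% (22% to 51%), beta 72% (63% to 84%) and epsilon 50.5% (48.5% to 53%), which stands above our epsilon; of eta it says “The reagent dependence is unmeasured”.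

The flasks give eta 33.9%, beta 72.4% and epsilon 50.6%, so beta comes highest.

    reagent + catalyst intermediate B → free catalyst + second product (k = 251 M⁻¹ s⁻¹)
    second substrate + free catalyst ⇌ catalyst intermediate B (K = 59.0 M⁻¹, k = 42200 M⁻¹ s⁻¹)
    second substrate + catalyst intermediate B → spent catalyst (k = 1.29 M⁻¹ s⁻¹)
    reagent + catalyst intermediate A → free catalyst + target (k = 426 M⁻¹ s⁻¹)
    starting material + free catalyst ⇌ catalyst intermediate A (K = 140 M⁻¹, k = 1600 M⁻¹ s⁻¹)

Eta's budget comes to 0.414, which is 0.625 of the mean. Beta ends 39 percentage points above eta, and that difference shrinks to 3.4 points in the run without the passing of second substrate + free catalyst into catalyst intermediate B, both ways, and to 8.3 points in the run without the passing of second substrate + catalyst intermediate B into spent catalyst, so these two steps open the gap together. A further flask like beta but charged with 0.0045 M of reagent has 0.250 of beta's reagent and keeps 0.218 of beta's budget, ending at 24.5% target.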